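(The data were computed from invented constants; the scatter is artificial.)

Within 3.00 min of the start the summer run reads 19% target, and by 20.0 min it reads 1%; that run is the flask now asked about.

| flask | starting material | second substrate | reagent | free catalyst | remark | time |
|---|---|---|---|---|---|---|
| summer | 0.13 M | 0.13 M | 0.13 M | 18 mM | the very flask that is asked about, followed so far |  |
| flask | 0.13 M | 0.130 M | 0.130 M | 18 mM |  | 40 min |

- summer (time / min: target / %): 0.833: 6; 1.67: 16; 3.00: 19; 5.00: 18; 10.0: 11; 20.0: 1

(each reading ± 2 percentage points)

- time, not beyond 40 min, at which the flask holds most target
- the amount of target, in percent of the starting material charged, at that time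

- steps that have been proposed: second substrate + free catalyst <-> catalyst intermediate B; reagent + catalyst intermediate B -> free catalyst + second product; target -> over-reaction product; reagent + catalyst intermediate A -> free catalyst + target; starting material + free catalyst <-> catalyst intermediate A

By the proposed steps, starting material binds free catalyst as catalyst intermediate A, and reagent turns that into target, which goes on to over-reaction product. Second substrate binds free catalyst as catalyst intermediate B, and reagent turns that into second product. So each target costs one reagent, and its over-reaction product carries the same cost. I therefore write the balance of the reagent as a budget b, the reagent charged over the starting material charged, here 100%. Reagent left, target, over-reaction product and second product, each counted in percent of the starting material charged, must add up to b. The highest reading takes a share f of it, 19.0%. My own reckoning is that reading itself, 19% at 3.00 min, with its scatter.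

The forecast says 19.5% at 3.5 min, on the ground that “the best time is early”.

The flask gives 19.0% at 3.13 min.

    second substrate + free catalyst ⇌ catalyst intermediate B (K = 7.90 M⁻¹, k = 0.210 M⁻¹ s⁻¹)
    reagent + catalyst intermediate B → free catalyst + second product (k = 0.0500 M⁻¹ s⁻¹)
    target → over-reaction product (k = 0.00600 s⁻¹)
    reagent + catalyst intermediate A → free catalyst + target (k = 1.00 M⁻¹ s⁻¹)
    starting material + free catalyst ⇌ catalyst intermediate A (K = 2.70 M⁻¹, k = 3.70 M⁻¹ s⁻¹)

At 3.13 min this flask holds 60.4% of its reagent, so 39.6% of b is spent and the peak stands with reagent in hand. At 3.64 min, a little later, this flask makes target at 0.903 of the rate at which it uses it up, each step taken net. The neighbour charged with 0.052 M of reagent has b = 40.0%, and f, carried over unchanged as an estimate, gives 7.60%. Its computed peak is 8.46%, and at 40.0 min that neighbour, with 0.313% of its reagent left (the limiting reagent), still holds 63.9% starting material.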